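**Retrosynthetic overview** (labdane numbering: ring A = C1–C5, C10; ring B = C5–C10; α = the face that carries H5, the C10 methyl, the C9 chain and the C3 oxygen)
- The route rests on ring B of the cis-fused decalin: quaternary C10 (methyl) and chain-bearing C9 sit next to the C8 methylidene, so they are the β- and α-carbons of a latent C8 ketone. Both bonds (C10–CH3, C9–C11) are cut at a C9=C10 octalone whose ring A (C3–O, C4 gem-diester, C5–H) is already complete.
- After the key step: the allyl group is cut to C11–C12 by ozonolysis, C8=O becomes C8=CH2, the C4 diester becomes C4(CH2OH)2, and C12–C13 is made by alkylating a phenylthio lactone, with sulfoxide elimination to the butenolide.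
- Before the key step: ring A is closed onto a ring-B cyclohexenone by a malonate aldol (C3–C4), and C3 is then corrected by oxidation and bulky-hydride reduction. The C1–C3 chain enters by conjugate addition and Saegusa–Ito oxidation.
- Absolute configuration: C5 comes from a palladium-catalysed asymmetric allylic alkylation of cyclohex-2-enyl acetate with diethyl malonate; C3, C10 and C9 are then set relative to C5.
- Ring order: ring B (purchased carbocycle), then ring A (aldol), then the lactone ring attached as a preformed unit.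

Key step: step 10

Remark: the (S,S)-ligand in step 2 is assigned from the usual sense of induction of this ligand class with cycloalk-2-enyl esters ((R,R)-ligand giving the (S)-malonate); if the sense proves opposite, the antipodal ligand is used.

**Step 1**
Reactants: 1 cyclohex-2-en-1-ol (racemic)
Product: 2 cyclohex-2-en-1-yl acetate (racemic)
Conditions: Ac2O, pyridine, DMAP (cat.), CH2Cl2, 0 °C → rt
Reagents that add atoms: acetic anhydride, CC(=O)OC(C)=O
Why: Nucleophile-catalysed O-acylation of a secondary allylic alcohol should give the allylic acetate needed for ionisation by palladium.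

**Step 2**
Reactants: 2 cyclohex-2-en-1-yl acetate; 3 diethyl malonate
Product: 4 diethyl 2-[(1R)-cyclohex-2-en-1-yl]propanedioate
Conditions: NaH, (n-C6H13)4NBr, [Pd(C3H5)Cl]2 (2.5 mol %), (1S,2S)-N,N'-bis[2-(diphenylphosphanyl)benzoyl]cyclohexane-1,2-diamine (7.5 mol %), CH2Cl2, 0 °C → rt
Reagents that add atoms: none
Why: In this Tsuji–Trost asymmetric allylic alkylation both enantiomers of 2 ionise to the same meso π-allylpalladium complex, and the chiral diphosphine should direct the malonate to one enantiotopic allyl terminus, which sets C5.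

**Step 3**
Reactants: 4 diethyl 2-[(1R)-cyclohex-2-en-1-yl]propanedioate
Product: 5 diethyl 2-[(1R)-4-oxocyclohex-2-en-1-yl]propanedioate
Conditions: Rh2(cap)4 (cap = caprolactamate, 1 mol %), t-BuOOH (70% aq., 5 equiv), CH2Cl2, rt
Reagents that add atoms: tert-butyl hydroperoxide, CC(C)(C)OO
Why: Radical allylic C–H oxidation should occur at the unhindered ring CH2 next to the alkene (future C8), because the tertiary allylic C5–H is shielded and inductively deactivated by the malonate, so the enone forms with C5 untouched.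

**Step 4**
Reactants: 5 diethyl 2-[(1R)-4-oxocyclohex-2-en-1-yl]propanedioate; 6 2-(2-bromoethyl)-1,3-dioxolane
Product: 8 diethyl 2-[(1R,2S)-2-[2-(1,3-dioxolan-2-yl)ethyl]-4-[(trimethylsilyl)oxy]cyclohex-3-en-1-yl]propanedioate (ring substituents trans), via alkylmagnesium bromide 7 (not isolated)
Conditions: 6, Mg, THF, 25 °C; then CuBr·SMe2 (10 mol %), TMSCl, HMPA, THF, −78 °C, 5 added; 2.3 equiv of 7 (one equivalent is taken up by the malonate C–H, which is restored on work-up); Et3N, pentane, cold aq. NaHCO3
Reagents that add atoms: chlorotrimethylsilane, C[Si](C)(C)Cl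
Why: Copper-catalysed, silyl-chloride-accelerated conjugate addition of the Grignard reagent should deliver the C1–C3 chain to C10 anti to the C5 substituent and trap the C8–C9 enolate regiospecifically as its silyl enol ether.

**Step 5**
Reactants: 8 silyl enol ether from step 4
Product: 9 diethyl 2-[(1S)-2-[2-(1,3-dioxolan-2-yl)ethyl]-4-oxocyclohex-2-en-1-yl]propanedioate
Conditions: Pd(OAc)2 (1.05 equiv), MeCN, rt
Reagents that add atoms: none
Why: Saegusa–Ito oxidation through the palladium enolate and β-hydride elimination of the C10–H should return the enone regiospecifically as C9=C10, removing the temporary C10 centre while C5 is unaffected.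

**Step 6**
Reactants: 9 diethyl 2-[(1S)-2-[2-(1,3-dioxolan-2-yl)ethyl]-4-oxocyclohex-2-en-1-yl]propanedioate
Product: 11 diethyl (4aR)-6-hydroxy-2-oxo-2,3,4,4a,7,8-hexahydronaphthalene-5,5(6H)-dicarboxylate (both C3 epimers), via aldehyde 10 (not isolated)
Conditions: 1 M HCl (0.3 equiv), THF/H2O (4:1), 45 °C; then K2CO3 (0.6 equiv), 0 °C → rt
Reagents that add atoms: water, O
Why: Acid hydrolysis of the dioxolane frees the C3 aldehyde, and the malonate C–H (the most acidic site) should then close ring A by a 6-exo-trig intramolecular aldol addition forming C3–C4; the C3 configuration is not relied on here.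

**Step 7**
Reactants: 11 ring-A aldol product (C3 epimers)
Product: 12 diethyl (4aR)-2,6-dioxo-2,3,4,4a,7,8-hexahydronaphthalene-5,5(6H)-dicarboxylate
Conditions: Dess–Martin periodinane, pyridine, CH2Cl2, 0 °C → rt
Reagents that add atoms: none
Why: Dess–Martin oxidation of the hindered secondary alcohol should converge both C3 epimers on one ketone, which cannot enolise towards the quaternary C4.

**Step 8**
Reactants: 12 C3 ketone
Product: 13 diethyl (4aR,6R)-6-hydroxy-2-oxo-2,3,4,4a,7,8-hexahydronaphthalene-5,5(6H)-dicarboxylate (3-OH α, cis to H5)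
Conditions: LiBH(s-Bu)3 (1.05 equiv), THF, −78 °C; AcOH quench at −78 °C
Reagents that add atoms: none
Why: In this substrate-controlled bulky-hydride reduction the reagent should attack C3 from the equatorial direction, because axial approach is opposed by the syn-axial hydrogens at C1 and C5, giving the axial α-alcohol cis to H5; the saturated, doubly ester-activated ketone is expected to react before the less electrophilic β,β-disubstituted enone.

**Step 9**
Reactants: 13 cis hydroxy enone
Product: 14 diethyl (4aR,6R)-6-[(tert-butyldimethylsilyl)oxy]-2-oxo-2,3,4,4a,7,8-hexahydronaphthalene-5,5(6H)-dicarboxylate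
Conditions: TBSOTf, 2,6-lutidine, CH2Cl2, −78 → 0 °C
Reagents that add atoms: tert-butyldimethylsilyl trifluoromethanesulfonate, CC(C)(C)[Si](C)(C)OS(=O)(=O)C(F)(F)F
Why: Silyl triflate silylation should cap the hindered axial alcohol, which blocks retro-aldol opening of ring A in the basic steps that follow.

**Step 10**
Reactants: 14 bicyclic C9=C10 enone; 15 methyllithium; 16 3-iodoprop-1-ene (allyl iodide)
Product: 19 diethyl (1S,4aR,6R,8aR)-6-[(tert-butyldimethylsilyl)oxy]-8a-methyl-2-oxo-1-(prop-2-en-1-yl)octahydronaphthalene-5,5(1H)-dicarboxylate, via lithium dimethylcuprate 17 (not isolated), via lithium enolate 18 (not isolated)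
Conditions: CuI, MeLi (2 equiv per Cu), Et2O, 0 °C; 14, −78 → −20 °C; then allyl iodide (5 equiv), HMPA/THF, −40 °C → rt
Reagents that add atoms: none
Why: Me2CuLi forms a π-complex with the enone and, through the β-cuprio (trivalent copper) enolate, transfers methyl to C10 by reductive elimination; the closest known reaction type is cuprate addition to ring-fusion octalones (cis-9-methyl-2-decalones) with alkylation of the regiodefined enolate. No ring is closed; the C10–CH3 and C9–C11 bonds are formed. Methyl is delivered axially with respect to ring B on the face of H5, because the opposite face is the axial direction of ring A and is blocked by the axial C4 ester, so the cis ring fusion should result. Enolate 18 is the C8–C9 isomer only and is allylated by SN2 attack on allyl iodide at C9 from the convex face of the cis-decalin, anti to the C1–C10 bond, which places the allyl group cis to the new methyl. The step needs 1,4- over 1,2-addition (soft cuprate), C- over O-allylation and C9 over C7 allylation (excess allyl iodide with HMPA at low temperature, before the enolate equilibrates); the C3 silyl ether prevents retro-aldol and the esters carry no α-hydrogen.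

**Step 11**
Reactants: 19 allyl ketone
Product: 22 diethyl (1S,4aR,6R,8aR)-6-[(tert-butyldimethylsilyl)oxy]-1-(2-hydroxyethyl)-8a-methyl-2-oxooctahydronaphthalene-5,5(1H)-dicarboxylate, via ozonide 20 (not isolated), via keto aldehyde 21 (not isolated)
Conditions: O3, CH2Cl2, −78 °C; PPh3, −78 °C → rt; then EtOH added (EtOH/CH2Cl2 3:7), NaBH4, −78 °C
Reagents that add atoms: ozone, [O-][O+]=O
Why: Ozonolysis cleaves the only alkene to the C12 aldehyde, and borohydride at −78 °C in ethanol/dichloromethane should reduce the aldehyde chemoselectively beside the hindered C8 ketone without touching the C9 centre.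

**Step 12**
Reactants: 22 hydroxy ketone
Product: 23 diethyl (1R,4aR,6R,8aS)-6-[(tert-butyldimethylsilyl)oxy]-1-(2-hydroxyethyl)-8a-methyl-2-methylideneoctahydronaphthalene-5,5(1H)-dicarboxylate
Conditions: Zn, CH2Br2, TiCl4, THF (reagent aged at 5 °C, excess); 22, CH2Cl2, 0 °C → rt
Reagents that add atoms: dibromomethane, BrCBr
Why: Takai–Lombardo methylenation with the non-basic zinc/titanium methylene reagent should convert the hindered, enolisable C8 ketone to the methylidene without epimerising C9, while esters and the silyl ether are tolerated and the free hydroxyl only consumes reagent.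

**Step 13**
Reactants: 23 methylidene diester
Product: 24 2-[(1R,4aR,6R,8aS)-6-[(tert-butyldimethylsilyl)oxy]-5,5-bis(hydroxymethyl)-8a-methyl-2-methylidenedecahydronaphthalen-1-yl]ethan-1-ol
Conditions: LiAlH4, THF, 0 °C → rt
Reagents that add atoms: none
Why: Hydride reduction of both neopentyl esters should give the C4 bis(hydroxymethyl) group; the alkene and the silyl ether are inert.

**Step 14**
Reactants: 24 triol
Product: 25 acetonide of 24 across the two C4 hydroxymethyl groups (spiro 2,2-dimethyl-1,3-dioxane at C4), C12–OH free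
Conditions: 2,2-dimethoxypropane, pyridinium p-toluenesulfonate (cat.), CH2Cl2, rt; MeOH added before work-up to cleave the mixed acetal at the primary hydroxyl
Reagents that add atoms: 2,2-dimethoxypropane, COC(C)(C)OC
Why: Acid-catalysed transacetalisation should tie the 1,3-diol into a six-membered isopropylidene acetal and leave the isolated primary alcohol free.

**Step 15**
Reactants: 25 acetonide alcohol
Product: 26 C12 iodide of 25
Conditions: PPh3, I2, imidazole, CH2Cl2, 0 °C
Reagents that add atoms: iodine, II
Why: Appel-type iodination through the alkoxyphosphonium salt and SN2 displacement should give the primary iodide under buffered conditions that spare the acetonide and the silyl ether.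

**Step 16**
Reactants: 27 3-bromooxolan-2-one (racemic); 28 benzenethiol
Product: 29 3-(phenylsulfanyl)oxolan-2-one (racemic)
Conditions: Et3N, CH2Cl2, 0 °C → rt
Reagents that add atoms: none
Why: SN2 displacement of the activated α-bromo lactone by thiolate should give the α-phenylthio lactone.

**Step 17**
Reactants: 26 C12 iodide; 29 3-(phenylsulfanyl)oxolan-2-one
Product: 31 C12-alkylated 3-(phenylsulfanyl)oxolan-2-one (both C13 epimers), via lactone lithium enolate 30 (not isolated)
Conditions: 29 (1.5 equiv), LiN(i-Pr)2, THF, −78 °C; then 26, HMPA, −78 °C → rt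
Reagents that add atoms: none
Why: Alkylation of the sulfur-stabilised lactone enolate with the unhindered primary iodide (SN2) should form C12–C13; the new centre is removed in the next step.

**Step 18**
Reactants: 31 alkylated phenylthio lactone
Product: 33 3-{2-[(1R,4aR,6R,8aS)-6-[(tert-butyldimethylsilyl)oxy]-8a-methyl-2-methylidene-5,5-bis(hydroxymethyl)decahydronaphthalen-1-yl]ethyl}furan-2(5H)-one as its C4 acetonide, via sulfoxide 32 (not isolated)
Conditions: mCPBA (1.0 equiv), CH2Cl2, −78 °C; solvent exchanged for toluene, 110 °C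
Reagents that add atoms: none
Why: Sulfide oxidation is much faster than epoxidation of the hindered methylidene at −78 °C, and thermal syn-elimination of the sulfoxide (sulfoxide pyrolysis) in an α-alkyl-α-sulfinyl γ-lactone should give the endocyclic C13=C14 butenolide.

**Step 19**
Reactants: 33 protected butenolide
Product: 34 3-{2-[(1R,4aR,6R,8aS)-6-hydroxy-5,5-bis(hydroxymethyl)-8a-methyl-2-methylidenedecahydronaphthalen-1-yl]ethyl}furan-2(5H)-one (target)
Conditions: HF (48% aq.), MeCN, 0 °C → rt
Reagents that add atoms: none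
Why: Aqueous hydrogen fluoride should cleave the silyl ether and hydrolyse the isopropylidene acetal in one acidic operation that the butenolide and the exocyclic alkene tolerate.

**Compound list**
1 | cyclohex-2-en-1-ol (racemic) | OC1C=CCCC1 | starting material
2 | cyclohex-2-en-1-yl acetate (racemic) | CC(=O)OC1C=CCCC1 | intermediate
3 | diethyl malonate | CCOC(=O)CC(=O)OCC | starting material
4 | diethyl 2-[(1R)-cyclohex-2-en-1-yl]propanedioate | C1CC[C@H](C=C1)C(C(=O)OCC)C(=O)OCC | intermediate
5 | diethyl 2-[(1R)-4-oxocyclohex-2-en-1-yl]propanedioate | O=C1CC[C@H](C=C1)C(C(=O)OCC)C(=O)OCC | intermediate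
6 | 2-(2-bromoethyl)-1,3-dioxolane | BrCCC1OCCO1 | starting material
7 | [2-(1,3-dioxolan-2-yl)ethyl]magnesium bromide | Br[Mg]CCC1OCCO1 | intermediate
8 | diethyl 2-[(1R,2S)-2-[2-(1,3-dioxolan-2-yl)ethyl]-4-[(trimethylsilyl)oxy]cyclohex-3-en-1-yl]propanedioate | C[Si](C)(C)OC1=C[C@@H](CCC2OCCO2)[C@@H](CC1)C(C(=O)OCC)C(=O)OCC | intermediate
9 | diethyl 2-[(1S)-2-[2-(1,3-dioxolan-2-yl)ethyl]-4-oxocyclohex-2-en-1-yl]propanedioate | O=C1CC[C@H](C(=C1)CCC2OCCO2)C(C(=O)OCC)C(=O)OCC | intermediate
10 | diethyl 2-[(1S)-4-oxo-2-(3-oxopropyl)cyclohex-2-en-1-yl]propanedioate | O=CCCC1=CC(=O)CC[C@H]1C(C(=O)OCC)C(=O)OCC | intermediate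
11 | diethyl (4aR)-6-hydroxy-2-oxo-2,3,4,4a,7,8-hexahydronaphthalene-5,5(6H)-dicarboxylate, both C3 (naphthalene C6) epimers | O=C1CC[C@H]2C(C(=O)OCC)(C(=O)OCC)C(O)CCC2=C1 | intermediate
12 | diethyl (4aR)-2,6-dioxo-2,3,4,4a,7,8-hexahydronaphthalene-5,5(6H)-dicarboxylate | O=C1CC[C@H]2C(C(=O)OCC)(C(=O)OCC)C(=O)CCC2=C1 | intermediate
13 | diethyl (4aR,6R)-6-hydroxy-2-oxo-2,3,4,4a,7,8-hexahydronaphthalene-5,5(6H)-dicarboxylate (3-OH cis to H5) | O=C1CC[C@H]2C(C(=O)OCC)(C(=O)OCC)[C@H](O)CCC2=C1 | intermediate
14 | diethyl (4aR,6R)-6-[(tert-butyldimethylsilyl)oxy]-2-oxo-2,3,4,4a,7,8-hexahydronaphthalene-5,5(6H)-dicarboxylate | O=C1CC[C@H]2C(C(=O)OCC)(C(=O)OCC)[C@H](O[Si](C)(C)C(C)(C)C)CCC2=C1 | intermediate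
15 | methyllithium | [Li]C | starting material
16 | 3-iodoprop-1-ene (allyl iodide) | C=CCI | starting material
17 | lithium dimethylcuprate | [Li+].C[Cu-]C | intermediate
18 | lithium C8–C9 enolate of the 10-methyl cis-decalone (H5 and 10-CH3 α) | [Li]OC=1CC[C@H]2C(C(=O)OCC)(C(=O)OCC)[C@H](O[Si](C)(C)C(C)(C)C)CC[C@@]2(C)C=1 | intermediate
19 | diethyl (1S,4aR,6R,8aR)-6-[(tert-butyldimethylsilyl)oxy]-8a-methyl-2-oxo-1-(prop-2-en-1-yl)octahydronaphthalene-5,5(1H)-dicarboxylate | O=C1CC[C@H]2C(C(=O)OCC)(C(=O)OCC)[C@H](O[Si](C)(C)C(C)(C)C)CC[C@@]2(C)[C@@H]1CC=C | intermediate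
20 | ozonide of 19 (1,2,4-trioxolan-3-ylmethyl group at C9, either configuration at the trioxolane carbon) | O=C1CC[C@H]2C(C(=O)OCC)(C(=O)OCC)[C@H](O[Si](C)(C)C(C)(C)C)CC[C@@]2(C)[C@@H]1CC3OCOO3 | intermediate
21 | diethyl (1S,4aR,6R,8aR)-6-[(tert-butyldimethylsilyl)oxy]-8a-methyl-2-oxo-1-(2-oxoethyl)octahydronaphthalene-5,5(1H)-dicarboxylate | O=C1CC[C@H]2C(C(=O)OCC)(C(=O)OCC)[C@H](O[Si](C)(C)C(C)(C)C)CC[C@@]2(C)[C@@H]1CC=O | intermediate
22 | diethyl (1S,4aR,6R,8aR)-6-[(tert-butyldimethylsilyl)oxy]-1-(2-hydroxyethyl)-8a-methyl-2-oxooctahydronaphthalene-5,5(1H)-dicarboxylate | O=C1CC[C@H]2C(C(=O)OCC)(C(=O)OCC)[C@H](O[Si](C)(C)C(C)(C)C)CC[C@@]2(C)[C@@H]1CCO | intermediate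
23 | diethyl (1R,4aR,6R,8aS)-6-[(tert-butyldimethylsilyl)oxy]-1-(2-hydroxyethyl)-8a-methyl-2-methylideneoctahydronaphthalene-5,5(1H)-dicarboxylate | C=C1CC[C@H]2C(C(=O)OCC)(C(=O)OCC)[C@H](O[Si](C)(C)C(C)(C)C)CC[C@@]2(C)[C@@H]1CCO | intermediate
24 | 2-[(1R,4aR,6R,8aS)-6-[(tert-butyldimethylsilyl)oxy]-5,5-bis(hydroxymethyl)-8a-methyl-2-methylidenedecahydronaphthalen-1-yl]ethan-1-ol | C=C1CC[C@H]2C(CO)(CO)[C@H](O[Si](C)(C)C(C)(C)C)CC[C@@]2(C)[C@@H]1CCO | intermediate
25 | acetonide of 24 across the C4 hydroxymethyl groups (spiro 2,2-dimethyl-1,3-dioxane), C12–OH free | C=C1CC[C@H]2C3(COC(C)(C)OC3)[C@H](O[Si](C)(C)C(C)(C)C)CC[C@@]2(C)[C@@H]1CCO | intermediate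
26 | C12 iodide of 25 | C=C1CC[C@H]2C3(COC(C)(C)OC3)[C@H](O[Si](C)(C)C(C)(C)C)CC[C@@]2(C)[C@@H]1CCI | intermediate
27 | 3-bromooxolan-2-one (α-bromo-γ-butyrolactone, racemic) | BrC1CCOC1=O | starting material
28 | benzenethiol | Sc1ccccc1 | starting material
29 | 3-(phenylsulfanyl)oxolan-2-one (racemic) | O=C1OCCC1Sc1ccccc1 | intermediate
30 | lithium enolate of 29 | [Li]OC1=C(Sc2ccccc2)CCO1 | intermediate
31 | 3-(phenylsulfanyl)oxolan-2-one alkylated at C3 by the C12 carbon of 26 (both C13 epimers) | C=C1CC[C@H]2C3(COC(C)(C)OC3)[C@H](O[Si](C)(C)C(C)(C)C)CC[C@@]2(C)[C@@H]1CCC1(Sc2ccccc2)CCOC1=O | intermediate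
32 | sulfoxide of 31 (stereoisomers at sulfur and C13) | C=C1CC[C@H]2C3(COC(C)(C)OC3)[C@H](O[Si](C)(C)C(C)(C)C)CC[C@@]2(C)[C@@H]1CCC1(S(=O)c2ccccc2)CCOC1=O | intermediate
33 | butenolide with 3-O-TBS ether and C4 acetonide | C=C1CC[C@H]2C3(COC(C)(C)OC3)[C@H](O[Si](C)(C)C(C)(C)C)CC[C@@]2(C)[C@@H]1CCC1=CCOC1=O | intermediate
34 | 3-{2-[(1R,4aR,6R,8aS)-6-hydroxy-5,5-bis(hydroxymethyl)-8a-methyl-2-methylidenedecahydronaphthalen-1-yl]ethyl}furan-2(5H)-one | C=C1CC[C@H]2C(CO)(CO)[C@H](O)CC[C@@]2(C)[C@@H]1CCC1=CCOC1=O | target

**Step count:** 19 steps in total; longest linear sequence 18 steps (steps 1–15 and 17–19, from cyclohex-2-en-1-ol).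

**Steps most likely to fail**

Step 10. C-allylation next to the new quaternary centre may be slow, so that enolate 18 equilibrates by proton transfer to the C7–C8 enolate, takes up allyl at C7 or twice, or reacts on the concave face. The fallback sets out from 14: the cuprate adduct is quenched at −78 °C with allyl chloroformate to give the allyl enol carbonate F1, which is treated with Pd(PPh3)4 (cat.) in THF at rt. This decarboxylative Tsuji allylation generates the palladium enolate and the π-allyl partner as an ion pair at the fixed C8–C9 position, without a free equilibrating enolate, and comes back to the route at 19.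

Step 8. Chemoselectivity may be lost through hydride attack at the enone carbonyl, and the C3 alkoxide may open by retro-aldol before the quench. The fallback sets out from 12: both carbonyl groups are reduced with excess LiBH(s-Bu)3 to the diol F2 (axial C3–OH, allylic C8–OH as either epimer), and the allylic alcohol alone is re-oxidised with MnO2 in CH2Cl2, which comes back to the route at 13.

Step 3. Hydrogen abstraction may also occur at the tertiary allylic C5–H, which would give the transposed enone and erase the stereocentre. In the fallback the C8 oxygen comes in with the electrophile. It sets out from diethyl malonate 3 and meso cis-cyclohex-2-ene-1,4-diyl diacetate F3 (available from cyclohexa-1,3-diene by palladium-catalysed 1,4-diacetoxylation). Desymmetrising allylic alkylation under the conditions of step 2, with the ligand enantiomer leading to the (1R)-malonate, gives the cis acetate F4 with overall retention. K2CO3 in EtOH frees the allylic alcohol F5, and MnO2 in CH2Cl2 oxidises it, which comes back to the route at 5.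

**Further compounds**
F1 | step 10 | allyl enol carbonate of the C8–C9 enolate (allyl carbonate on O8 of 18) | C=CCOC(=O)OC=1CC[C@H]2C(C(=O)OCC)(C(=O)OCC)[C@H](O[Si](C)(C)C(C)(C)C)CC[C@@]2(C)C=1
F2 | step 8 | diethyl (4aR,6R)-2,6-dihydroxy-2,3,4,4a,7,8-hexahydronaphthalene-5,5(6H)-dicarboxylate (either C8 carbinol epimer) | OC1CC[C@H]2C(C(=O)OCC)(C(=O)OCC)[C@H](O)CCC2=C1
F3 | step 3 | meso cis-cyclohex-2-ene-1,4-diyl diacetate | CC(=O)O[C@@H]1C=C[C@H](OC(C)=O)CC1
F4 | step 3 | diethyl 2-[(1R,4S)-4-acetoxycyclohex-2-en-1-yl]propanedioate (cis) | CC(=O)O[C@H]1CC[C@H](C=C1)C(C(=O)OCC)C(=O)OCC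
F5 | step 3 | diethyl 2-[(1R,4S)-4-hydroxycyclohex-2-en-1-yl]propanedioate (cis) | O[C@H]1CC[C@H](C=C1)C(C(=O)OCC)C(=O)OCC
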